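The runs come from a simulation with constants of no real substance, noise included.

The time asked, 8.0 h, is twice the last reading of either earlier run, so I need a quantity that runs straight in time.

| flask | electrophile | nucleophile | free base | remark | time |
|---|---|---|---|---|---|
| Wednesday's | 0.82 M | 2.05 M | 0.18 M | run made earlier |  |
| Friday's | 0.82 M | 2.05 M | 0.33 M | run made earlier |  |
| teal | 0.82 M | 2.05 M | 0.250 M |  | 8.0 h |
| amber | 0.82 M | 2.05 M | 0.370 M |  | 8.0 h |

| run | time / h | electrophile / % | target / % |
|---|---|---|---|
| Wednesday's | 0.200 | 98.2 | 1.5 |
| Wednesday's | 0.667 | 96.0 | 4.6 |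
| Wednesday's | 1.00 | 93.6 | 6.6 |
| Wednesday's | 1.50 | 90.6 | 9.2 |
| Wednesday's | 2.50 | 85.2 | 14.5 |
| Wednesday's | 3.00 | 83.3 | 17.3 |
| Wednesday's | 4.00 | 78.1 | 21.9 |
| Friday's | 0.500 | 96.5 | 3.4 |
| Friday's | 1.00 | 93.1 | 7.1 |
| Friday's | 1.50 | 90.6 | 9.4 |
| Friday's | 2.50 | 84.7 | 15.0 |
| Friday's | 3.00 | 83.1 | 17.2 |
| Friday's | 4.00 | 78.4 | 21.9 |

(scatter of a reading: 0.3 percentage points)

- part of the electrophile that has reacted at the end, teal
- part of the electrophile that has reacted at the end, amber
- what raising the concentration of free base from its lowest to its highest value here does to the part of the electrophile that has reacted (changes below 5 percentage points count as none) (it falls / no change / it rises)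



I count electrophile, the limiting reagent, and nucleophile as spent one for one, and go to logarithms. The log-gap is the natural logarithm of the fraction of nucleophile left over the fraction of electrophile left, and under a second-order law it grows evenly in time. Wednesday's electrophile at 4.00 h, 78.1%, gives a growth per hour, the gap rate, of 0.0389 h⁻¹. Friday's target at 3.00 h, 17.2%, is another species in another run, with 0.33 M of free base against Wednesday's 0.18 M, and it gives 0.0392 h⁻¹.

Carried to 8.0 h and solved for the part reacted, the first gives 37.8% and the second 38.0%. The two ways agree, so I trust that figure. Teal and amber have the same charges of electrophile and nucleophile, so I commit to it for both, with no change between them. But Wednesday's target ended at 21.9% against a free base share of 22.0% of the electrophile charge, so neither run shows what happens past that share.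

The forecast differs from me on teal. It gives 30.5% for teal, lower than mine, and 38% for amber, with the trend it rises. Its grounds are that free base takes up the acid one for one, “assuming the nucleophile cannot take over as base”.

Teal gives 36.9% and amber 37.1%, a change of 0.11 percentage points, so the trend is no change.

    acid set free + free base ⇌ salt of the base (K = 3.98 × 10⁵ M⁻¹, k = 0.125 M⁻¹ min⁻¹)
    electrophile + nucleophile → acid set free + target (k = 5.57 × 10⁻⁴ M⁻¹ min⁻¹)
    nucleophile + acid set free ⇌ idle adduct, settled at all times (K = 0.130 M⁻¹)
    nucleophile + target → over-reaction product (k = 6.01 × 10⁻⁵ M⁻¹ min⁻¹)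
    nucleophile + acid set free ⇌ protonated nucleophile, settled at all times (K = 27.0 M⁻¹)

Teal's own gap rate from that result is 0.0377 h⁻¹, just under the reading. Teal stands above 30.5% at 8.00 h with 81.6% of its free base still free, holding 0.249 M of protonated nucleophile against 0.0461 M of salt of the base, and the step of acid set free with free base makes no difference. Teal's figure is owed in part to the falling level of nucleophile, acting together with the time allowed: with that fall taken away teal gives 42.2%, and at 80.0 h it gives 93.2%. Scaled to the excess of nucleophile over electrophile, the gap rate gives 24.2% for a flask like teal with 1.2 M of nucleophile. That flask stands at 23.6% reacted at 8.00 h.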